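**Retrosynthetic overview**
- The target is opened at C3–OH: a late C3–H hydroxylation of the (2S)-flavanone (the flavanone 3-hydroxylase step), trans by 1,2-induction from C2.
- The (2S)-flavanone comes from an unprotected 2',6'-dihydroxychalcone by an enantioselective, chalcone-isomerase-like 6-endo oxa-Michael closure. This is the only ring formed (the pyranone ring, ring C); rings A and B are bought.
- The chalcone comes from a Claisen–Schmidt union of a 4-O-alkylated phloroacetophenone with 4-hydroxybenzaldehyde (the chalcone synthase stage).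
- The (E)-4-hydroxyprenyl ether is put on the 4-OH of phloroacetophenone at the start, using an (E)-chloro alcohol made from isoprene monoxide. No protecting group is ever isolated.

The pseudoenantiomer of the thiourea in step 4 is chosen so that the (2S)-flavanone is formed; analysis (CD, chiral HPLC) confirms the series.

**Route**

Step 1
Reactants: 1 2-methyl-2-vinyloxirane (isoprene monoxide, racemic)
Product: 2 (E)-4-chloro-2-methylbut-2-en-1-ol
Conditions: TiCl4 (1.1 equiv), CH2Cl2, −85 °C, 1 h; then H2O
Reagents that add atoms: titanium tetrachloride, Cl[Ti](Cl)(Cl)Cl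
Why: SN2'-type (conjugate) opening of the Lewis-acid-activated vinyl epoxide by chloride at the vinyl terminus, the bulky CH2O–TiCl3 arm turning away from the new CH2Cl group so that the (E)-trisubstituted alkene results; the stereocentre of racemic 1 is destroyed in the process.

Step 2
Reactants: 2 (E)-4-chloro-2-methylbut-2-en-1-ol; 3 2',4',6'-trihydroxyacetophenone (phloroacetophenone, 1.5 equiv)
Product: 4 1-{2,6-dihydroxy-4-[(E)-4-hydroxy-3-methylbut-2-enyloxy]phenyl}ethanone
Conditions: K2CO3 (1.0 equiv), KI (0.1 equiv), acetone, 45 °C, 16 h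
Reagents that add atoms: none
Why: Williamson ether synthesis in which the 4-OH of 3 (para to the acetyl group, not hydrogen-bonded, the most acidic) is the only hydroxyl ionised by one equivalent of K2CO3 and displaces the primary allylic chloride by SN2, so the (E)-alkene is kept and the two chelated ortho-hydroxyls stay free.

Step 3
Reactants: 4 1-{2,6-dihydroxy-4-[(E)-4-hydroxy-3-methylbut-2-enyloxy]phenyl}ethanone; 5 4-hydroxybenzaldehyde (2.5 equiv)
Product: 6 (E)-1-{2,6-dihydroxy-4-[(E)-4-hydroxy-3-methylbut-2-enyloxy]phenyl}-3-(4-hydroxyphenyl)prop-2-en-1-one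
Conditions: KOH (60% aq, 15 equiv), EtOH, argon, rt, 72 h; pour onto ice/aq HCl (pH 3), cold EtOAc extraction, use crude or crystallised within hours
Reagents that add atoms: none
Why: Claisen–Schmidt (crossed aldol) condensation in which the methyl ketone enolate adds to the aldehyde and E1cB loss of water gives the (E)-enone, which stays open as its phenoxide in strong base and is isolated by cold acidification before it can cyclise.

Step 4
Reactants: 6 (E)-1-{2,6-dihydroxy-4-[(E)-4-hydroxy-3-methylbut-2-enyloxy]phenyl}-3-(4-hydroxyphenyl)prop-2-en-1-one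
Product: 7 (2S)-5-hydroxy-7-[(E)-4-hydroxy-3-methylbut-2-enyloxy]-2-(4-hydroxyphenyl)chroman-4-one
Conditions: N-[3,5-bis(trifluoromethyl)phenyl]thiourea of 9-amino-9-deoxy-epi-quinidine or 9-amino-9-deoxy-epi-quinine (10 mol%, the pseudoenantiomer that gives 2S), toluene/2-MeTHF 4:1, −30 °C, 48 h; short acid-washed silica pad, recrystallise to raise ee
Reagents that add atoms: none
Why: Proposed new method: the bifunctional catalyst acts as a small-molecule chalcone isomerase, its thiourea N–H bonds holding the enone carbonyl (oxyanion hole) while the quinuclidine nitrogen deprotonates one of the two equivalent ortho-hydroxyls, so the phenoxide adds 6-endo to one enantioface of the enone and sets C2 as S, and the 5-OH···O=C hydrogen bond of the product makes closure effectively irreversible at −30 °C so the kinetic ee is kept; the closest known reaction type is the cinchona-thiourea-catalysed asymmetric intramolecular oxa-Michael addition of simple 2'-hydroxychalcones to flavanones.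

Step 5
Reactants: 7 (2S)-5-hydroxy-7-[(E)-4-hydroxy-3-methylbut-2-enyloxy]-2-(4-hydroxyphenyl)chroman-4-one
Product: 10 (2R,3R)-3,5-dihydroxy-7-[(E)-4-hydroxy-3-methylbut-2-enyloxy]-2-(4-hydroxyphenyl)chroman-4-one (target), via persilylated 4-silyloxy-2H-chromene 8 (not isolated), via silyloxy epoxide 9 (not isolated)
Conditions: Me3SiOTf (5 equiv), Et3N (7 equiv), CH2Cl2, −78 → 0 °C; evaporate, pentane, filter; DMDO (1.1 equiv, acetone), CH2Cl2, −78 → −40 °C; aq HCl (1 mol/L), THF, 0 °C
Reagents that add atoms: dimethyldioxirane, CC1(C)OO1 (gives the C3 oxygen); trimethylsilyl triflate, C[Si](C)(C)OS(=O)(=O)C(F)(F)F (its silyl groups are in 8 and 9 only and are gone in 10)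
Why: Rubottom oxidation in which soft enolisation silylates all three hydroxyls and the ketone without forming a free enolate (so no retro-oxa-Michael racemisation), DMDO epoxidises the electron-rich silyl enol ether faster than the side-chain alkene (deactivated by two allylic oxygens) and from the face opposite the 2-aryl group, and mild acid hydrolyses 9 to the trans-3-hydroxy ketone, so C3 is set R by relay from C2 (the C2 descriptor changes from S to R only because the CIP priorities change).

**Compound list**

1 | 2-methyl-2-vinyloxirane (racemic) | C=CC1(C)CO1 | starting material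
2 | (E)-4-chloro-2-methylbut-2-en-1-ol | C/C(=C\CCl)CO | intermediate
3 | 2',4',6'-trihydroxyacetophenone | CC(=O)c1c(O)cc(O)cc1O | starting material
4 | 1-{2,6-dihydroxy-4-[(E)-4-hydroxy-3-methylbut-2-enyloxy]phenyl}ethanone | C/C(=C\COc1cc(O)c(C(C)=O)c(O)c1)CO | intermediate
5 | 4-hydroxybenzaldehyde | O=Cc1ccc(O)cc1 | starting material
6 | (E)-1-{2,6-dihydroxy-4-[(E)-4-hydroxy-3-methylbut-2-enyloxy]phenyl}-3-(4-hydroxyphenyl)prop-2-en-1-one | C/C(=C\COc1cc(O)c(C(=O)/C=C/c2ccc(O)cc2)c(O)c1)CO | intermediate
7 | (2S)-5-hydroxy-7-[(E)-4-hydroxy-3-methylbut-2-enyloxy]-2-(4-hydroxyphenyl)chroman-4-one | C/C(=C\COc1cc(O)c2c(c1)O[C@H](c1ccc(O)cc1)CC2=O)CO | intermediate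
8 | (2S)-4,5-bis(trimethylsilyloxy)-2-[4-(trimethylsilyloxy)phenyl]-7-[(E)-3-methyl-4-(trimethylsilyloxy)but-2-enyloxy]-2H-chromene (not isolated) | C/C(=C\COc1cc(O[Si](C)(C)C)c2c(c1)O[C@H](c1ccc(O[Si](C)(C)C)cc1)C=C2O[Si](C)(C)C)CO[Si](C)(C)C | intermediate
9 | 3,4-epoxide of 8, oxirane oxygen trans to the 2-aryl group, 4-OSiMe3 cis to it (not isolated) | C/C(=C\COc1cc(O[Si](C)(C)C)c2c(c1)O[C@H](c1ccc(O[Si](C)(C)C)cc1)[C@H]1O[C@@]21O[Si](C)(C)C)CO[Si](C)(C)C | intermediate
10 | (2R,3R)-3,5-dihydroxy-7-[(E)-4-hydroxy-3-methylbut-2-enyloxy]-2-(4-hydroxyphenyl)chroman-4-one | C/C(=C\COc1cc(O)c2c(c1)O[C@H](c1ccc(O)cc1)[C@@H](O)C2=O)CO | target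

**Totals**
Total step count: 5. Longest linear sequence: 5 steps (1 → 2 → 4 → 6 → 7 → 10); 3 and 5 are bought and enter in steps 2 and 3.

**Steps most likely to fail, with fallbacks**

Step 4 (asymmetric ring closure). Risks: the uncatalysed cyclisation of a 2',6'-dihydroxychalcone is fast, the acidic B-ring 4-OH can tie up the catalyst base, and the ee may be poor. Fallback: it sets out from 6, which is cyclised without asymmetric induction (NaOAc, EtOH, reflux) to the racemic flavanone F2. The racemate is resolved by preparative HPLC on an amylose tris(3,5-dimethylphenylcarbamate) phase into 7 and the (2R)-flavanone F3. F3 is reopened to 6 with cold aq KOH and cyclised again, so no material is lost. The fallback comes back at 7.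

Step 5 (one-flask silylation, Rubottom oxidation, desilylation). Risks: incomplete enol silylation, competing epoxidation of the side-chain alkene, and loss of ee if ring opening occurs. Fallback: it sets out from 7, which is silylated with t-BuMe2SiCl and imidazole in DMF to the bis-silyl ether F4 (4'-O and side-chain O silylated, chelated 5-OH left free). F4 is converted with LiN(SiMe3)2 (2.2 equiv, THF, −78 °C) into its phenoxide–enolate dianion, which is hydroxylated with 2-(phenylsulfonyl)-3-phenyloxaziridine anti to the 2-aryl group to give the bis-silyl trans-dihydroflavonol F5; the oxaziridine does not touch the alkene. HF·pyridine in THF at 0 °C then removes both silyl groups, and the fallback comes back at 10.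

Step 3 (unprotected Claisen–Schmidt condensation). Risks: the phenoxide of 5 is a poor electrophile, so conversion may be low, and 6 can cyclise during work-up. Fallback: it sets out from 2, which alkylates commercial racemic naringenin F1 at its most acidic 7-OH (K2CO3, acetone, 50 °C) to give the racemic flavanone F2. F2 is opened by E1cB retro-oxa-Michael reaction in aq KOH (20%, 0 °C → rt), and cold acidification precipitates the chalcone. The fallback comes back at 6.

**Further compounds**

F1 | step 3 | racemic naringenin (purchased) | O=C1CC(c2ccc(O)cc2)Oc2cc(O)cc(O)c12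
F2 | step 3 | racemic 5-hydroxy-7-[(E)-4-hydroxy-3-methylbut-2-enyloxy]-2-(4-hydroxyphenyl)chroman-4-one | C/C(=C\COc1cc(O)c2c(c1)OC(c1ccc(O)cc1)CC2=O)CO
F3 | step 4 | (2R)-5-hydroxy-7-[(E)-4-hydroxy-3-methylbut-2-enyloxy]-2-(4-hydroxyphenyl)chroman-4-one | C/C(=C\COc1cc(O)c2c(c1)O[C@@H](c1ccc(O)cc1)CC2=O)CO
F4 | step 5 | (2S)-2-[4-(tert-butyldimethylsilyloxy)phenyl]-7-[(E)-4-(tert-butyldimethylsilyloxy)-3-methylbut-2-enyloxy]-5-hydroxychroman-4-one | C/C(=C\COc1cc(O)c2c(c1)O[C@H](c1ccc(O[Si](C)(C)C(C)(C)C)cc1)CC2=O)CO[Si](C)(C)C(C)(C)C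
F5 | step 5 | (2R,3R)-2-[4-(tert-butyldimethylsilyloxy)phenyl]-7-[(E)-4-(tert-butyldimethylsilyloxy)-3-methylbut-2-enyloxy]-3,5-dihydroxychroman-4-one | C/C(=C\COc1cc(O)c2c(c1)O[C@H](c1ccc(O[Si](C)(C)C(C)(C)C)cc1)[C@@H](O)C2=O)CO[Si](C)(C)C(C)(C)C
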